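**Plan**
1. Cuts, in order: the lactone C3–CH2Ar bond (enolate alkylation) gives lactone 18 and benzyl bromide 32; the lactone ring of 18 goes back to aldehyde 13 (Stobbe condensation, asymmetric hydrogenation); the C3a–C3 bond of the dihydrobenzofuran goes back to flavanone 6 (reverse 1,2-aryl shift); the Cα–Cβ bond of the open unit goes back to aldehyde 25 and (E)-cinnamylboronate 24.
2. Enabling feature: in the 2-aryl-3-(hydroxymethyl)-2,3-dihydrobenzofuran, C3 carries both ring carbon C3a and an exocyclic one-carbon group. Moving C3a back onto that carbon gives a chroman-4-one (O1–C2–C3–C4(=O)–C4a), so an oxidative 1,2-shift of C4a from C4 to C3 contracts the pyranone to the furan ring and expels C4 as the ester that becomes CH2OH.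
3. Forward order: chromone, flavanone (pyranone ring), ring contraction (furan ring), aldehyde, butyrolactone ring. Separately: aryl bromide, styrene, allylboronate, anti homoallylic alcohol, 1,3-diol, benzyl bromide. Then lactone alkylation, desilylation, hydrogenolysis.
4. Stereochemistry: dihydrobenzofuran C2 from the chiral palladium catalyst, C3 from C2 (trans) in the ring contraction; lactone C4 from rhodium-catalysed asymmetric hydrogenation, C3 from C4 (trans alkylation); both open-chain centers from a chiral phosphoric acid catalysed (E)-allylboration (anti via the chair transition state).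

Key step: step 4

Assumption: each chiral catalyst is named in the hand expected to give the drawn configuration; if a first run shows the opposite sense, the antipodal ligand is used with no other change.
Abbreviations: DBF = the (2S,3R)-2-[4-(benzyloxy)-3-methoxyphenyl]-7-methoxy-3-({[tri(propan-2-yl)silyl]oxy}methyl)-2,3-dihydro-1-benzofuran-5-yl group; (R)-t-BuPyOx = (R)-4-tert-butyl-2-(pyridin-2-yl)-4,5-dihydro-1,3-oxazole; (S)-TRIP = (S)-3,3'-bis(2,4,6-triisopropylphenyl)-1,1'-binaphthyl-2,2'-diyl hydrogen phosphate; Bpin = 4,4,5,5-tetramethyl-1,3,2-dioxaborolan-2-yl.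

**Route**

Step 1
Reactants: 1 1-(2-hydroxy-3-methoxyphenyl)ethan-1-one
Product: 2 1-(5-bromo-2-hydroxy-3-methoxyphenyl)ethan-1-one
Conditions: NBS (1.05 equiv), MeCN, 0 °C to rt
Reagents that add atoms: N-bromosuccinimide O=C1CCC(=O)N1Br
Why: Electrophilic aromatic bromination should go para to the phenol OH, the only free position activated by OH and meta to the acetyl group.

Step 2
Reactants: 2 1-(5-bromo-2-hydroxy-3-methoxyphenyl)ethan-1-one
Product: 4 6-bromo-8-methoxy-4H-chromen-4-one, via enaminone 3 (not isolated)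
Conditions: Me2NCH(OMe)2, toluene, 100 °C; then conc. HCl, CH2Cl2, 40 °C
Reagents that add atoms: N,N-dimethylformamide dimethyl acetal COC(OC)N(C)C
Why: Enaminone formation at the methyl ketone, then acid-induced conjugate addition of the phenol and loss of dimethylamine, is the standard enaminone chromone synthesis.

Step 3
Reactants: 4 6-bromo-8-methoxy-4H-chromen-4-one; 5 [4-(benzyloxy)-3-methoxyphenyl]boronic acid
Product: 6 (2S)-2-[4-(benzyloxy)-3-methoxyphenyl]-6-bromo-8-methoxy-2,3-dihydro-4H-chromen-4-one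
Conditions: Pd(OCOCF3)2 (5 mol %), (R)-t-BuPyOx (6 mol %), NH4PF6 (30 mol %), H2O (5 equiv), ClCH2CH2Cl, 60 °C
Reagents that add atoms: none
Why: Asymmetric conjugate addition of the arylboronic acid to the chromone under divalent palladium catalysis, in which the pyridine–oxazoline ligand selects the face of C2 (2S) and the aryl bromide stays inert because no zerovalent palladium cycle operates.

Step 4
Reactants: 6 (2S)-2-[4-(benzyloxy)-3-methoxyphenyl]-6-bromo-8-methoxy-2,3-dihydro-4H-chromen-4-one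
Product: 9 methyl (2S,3S)-2-[4-(benzyloxy)-3-methoxyphenyl]-5-bromo-7-methoxy-2,3-dihydro-1-benzofuran-3-carboxylate, via enol ether 7 (not isolated), via iodane 8 (not isolated)
Conditions: PhI(OAc)2 (1.2 equiv), conc. H2SO4 (2 equiv), HC(OMe)3, 0 °C to rt
Reagents that add atoms: trimethyl orthoformate COC(OC)OC
Why: Acid and orthoformate turn the C4 ketone into enol ether 7; PhI(OAc)2 attacks C3 anti to the equatorial C2 aryl group and methanol adds at C4 to give the trans 3-iodanyl 4,4-dimethyl ketal 8, whose equatorial C3–I bond is antiperiplanar to the C4–C4a bond. Loss of iodobenzene is assisted by ring A carbon C4a (activated by the ortho ring oxygen), which bridges C3 as a phenonium ion with inversion at C3 and then releases C4 as a dimethoxycarbenium ion that collapses to the methyl ester. The closest known reaction is the trivalent iodine (or thallium trinitrate) oxidative ring contraction of flavanones to methyl 2-aryl-2,3-dihydrobenzofuran-3-carboxylates, the cyclic form of the aryl ketone to arylalkanoate 1,2-aryl shift. The five-membered O1–C2–C3–C3a–C7a ring closes by this suprafacial 1,2-shift (3-exo-tet ipso attack of C4a on C3, then cleavage of C4–C4a), so the six-membered pyranone contracts and the C3a–C3 bond forms. The new center C3 is controlled by C2: iodination trans to the aryl group followed by inversion places the ester trans to it (2S,3S), and C2 itself is not touched. The step needs ring A to migrate in preference to the C2 aryl group (isoflavone) and to loss of H-3 (flavone); the diequatorial geometry of 8, in which only C4a is antiperiplanar to the leaving group, should secure this.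

Step 5
Reactants: 9 methyl (2S,3S)-2-[4-(benzyloxy)-3-methoxyphenyl]-5-bromo-7-methoxy-2,3-dihydro-1-benzofuran-3-carboxylate
Product: 10 [(2S,3R)-2-[4-(benzyloxy)-3-methoxyphenyl]-5-bromo-7-methoxy-2,3-dihydro-1-benzofuran-3-yl]methanol
Conditions: DIBAL-H (2.5 equiv), CH2Cl2, −78 to 0 °C; Rochelle salt work-up
Reagents that add atoms: none
Why: Ester-to-alcohol hydride reduction under non-basic conditions should leave the aryl bromide, the benzyl ether and both stereocenters untouched (no enolisation at C3).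

Step 6
Reactants: 10 [(2S,3R)-2-[4-(benzyloxy)-3-methoxyphenyl]-5-bromo-7-methoxy-2,3-dihydro-1-benzofuran-3-yl]methanol
Product: 11 {[(2S,3R)-2-[4-(benzyloxy)-3-methoxyphenyl]-5-bromo-7-methoxy-2,3-dihydro-1-benzofuran-3-yl]methoxy}tri(propan-2-yl)silane
Conditions: TIPSCl, imidazole, DMF, rt
Reagents that add atoms: chlorotri(propan-2-yl)silane CC(C)[Si](Cl)(C(C)C)C(C)C
Why: Silylation of the primary alcohol; TIPS is chosen to survive the organolithium, alkoxide and dilute acid steps that follow.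

Step 7
Reactants: 11 {[(2S,3R)-2-[4-(benzyloxy)-3-methoxyphenyl]-5-bromo-7-methoxy-2,3-dihydro-1-benzofuran-3-yl]methoxy}tri(propan-2-yl)silane
Product: 13 (2S,3R)-2-[4-(benzyloxy)-3-methoxyphenyl]-7-methoxy-3-({[tri(propan-2-yl)silyl]oxy}methyl)-2,3-dihydro-1-benzofuran-5-carbaldehyde (DBF-CHO), via aryllithium 12 (not isolated)
Conditions: n-BuLi (1.1 equiv), THF, −78 °C; then DMF, −78 to 0 °C; aq. NH4Cl
Reagents that add atoms: N,N-dimethylformamide CN(C)C=O
Why: Bromine–lithium exchange followed by formylation with DMF, the ethers being inert at −78 °C.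

Step 8
Reactants: 13 DBF-CHO; 14 dimethyl butanedioate
Product: 15 (3E)-4-DBF-3-(methoxycarbonyl)but-3-enoic acid
Conditions: NaOMe, MeOH, reflux; then cold 2 M HCl
Reagents that add atoms: none
Why: Stobbe condensation (succinate aldol, lactonisation to the paraconate, E1cB ring opening) should give the (E)-arylidenesuccinic half-ester with the carboxylic acid on the CH2 arm.

Step 9
Reactants: 15 (3E)-4-DBF-3-(methoxycarbonyl)but-3-enoic acid
Product: 16 (3R)-4-DBF-3-(methoxycarbonyl)butanoic acid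
Conditions: H2 (5 atm), [Rh(cod)((S,S)-Et-DuPhos)]BF4 (1 mol %), Et3N (1 equiv), MeOH, rt
Reagents that add atoms: none
Why: Rhodium–bisphosphine asymmetric hydrogenation of the itaconate-type half-ester, in which the chelating carboxylate and the ligand set the new center (3R) and the benzyl ether is not cleaved under homogeneous conditions.

Step 10
Reactants: 16 (3R)-4-DBF-3-(methoxycarbonyl)butanoic acid
Product: 18 (4R)-4-(DBF-methyl)oxolan-2-one, via hydroxy acid 17 (not isolated)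
Conditions: KOH (1.0 equiv), EtOH; CaCl2, NaBH4, EtOH, 0 °C to rt; then 2 M HCl, rt
Reagents that add atoms: none
Why: Calcium borohydride reduces the ester but not the carboxylate, and acidification lactonises the γ-hydroxy acid without touching the stereocenter.

Step 11
Reactants: 19 methyl 3-bromo-4-hydroxy-5-methoxybenzoate
Product: 20 methyl 4-(benzyloxy)-3-bromo-5-methoxybenzoate
Conditions: BnBr, K2CO3, DMF, 60 °C
Reagents that add atoms: benzyl bromide BrCc1ccccc1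
Why: Williamson etherification of the phenol.

Step 12
Reactants: 20 methyl 4-(benzyloxy)-3-bromo-5-methoxybenzoate; 21 2-ethenyl-4,4,5,5-tetramethyl-1,3,2-dioxaborolane
Product: 22 methyl 4-(benzyloxy)-3-ethenyl-5-methoxybenzoate
Conditions: PdCl2(dppf) (3 mol %), K2CO3, dioxane/H2O, 85 °C
Reagents that add atoms: none
Why: Suzuki–Miyaura vinylation of the aryl bromide.

Step 13
Reactants: 22 methyl 4-(benzyloxy)-3-ethenyl-5-methoxybenzoate; 23 4,4,5,5-tetramethyl-2-(prop-2-en-1-yl)-1,3,2-dioxaborolane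
Product: 24 methyl 4-(benzyloxy)-3-methoxy-5-[(1E)-3-(Bpin)prop-1-en-1-yl]benzoate
Conditions: second-generation Grubbs catalyst RuCl2(=CHPh)(H2IMes)(PCy3) (5 mol %), 23 (3 equiv), CH2Cl2, 40 °C
Reagents that add atoms: none
Why: Olefin cross-metathesis of the styrene with excess allylboronate releases ethene and should give the aryl-conjugated (E)-alkene as the favoured isomer.

Step 14
Reactants: 24 methyl 4-(benzyloxy)-3-methoxy-5-[(1E)-3-(Bpin)prop-1-en-1-yl]benzoate; 25 4-(benzyloxy)-3-methoxybenzaldehyde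
Product: 27 methyl 4-(benzyloxy)-3-{(1S,2R)-1-[4-(benzyloxy)-3-methoxyphenyl]-1-hydroxybut-3-en-2-yl}-5-methoxybenzoate, via pinacol borate 26 (not isolated)
Conditions: (S)-TRIP (5 mol %), 4 Å MS, toluene, −30 °C to rt; aqueous work-up
Reagents that add atoms: none
Why: Chiral phosphoric acid catalysed allylboration through a closed chair transition state, in which the (E)-γ-aryl group and the aldehyde aryl group are both equatorial (anti adduct) and the catalyst selects the aldehyde face (1S, hence 2R).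

Step 15
Reactants: 27 methyl 4-(benzyloxy)-3-{(1S,2R)-1-[4-(benzyloxy)-3-methoxyphenyl]-1-hydroxybut-3-en-2-yl}-5-methoxybenzoate
Product: 29 methyl 4-(benzyloxy)-3-{(1S,2S)-1-[4-(benzyloxy)-3-methoxyphenyl]-1,3-dihydroxypropan-2-yl}-5-methoxybenzoate, via ozonide 28 (not isolated)
Conditions: O3, CH2Cl2, −78 °C (Sudan red end point); then NaBH4, MeOH, −78 °C to rt
Reagents that add atoms: ozone [O-][O+]=O
Why: Ozonolysis with borohydride work-up reduces the cleavage product as it forms, so the α-aryl center should not epimerise and the benzoate is untouched.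

Step 16
Reactants: 29 methyl 4-(benzyloxy)-3-{(1S,2S)-1-[4-(benzyloxy)-3-methoxyphenyl]-1,3-dihydroxypropan-2-yl}-5-methoxybenzoate
Product: 30 methyl 4-(benzyloxy)-3-{(1S,2S)-1-[4-(benzyloxy)-3-methoxyphenyl]-1,3-bis[(tert-butyldimethylsilyl)oxy]propan-2-yl}-5-methoxybenzoate
Conditions: TBSOTf (2.5 equiv), 2,6-lutidine, CH2Cl2, −78 to 0 °C
Reagents that add atoms: tert-butyldimethylsilyl trifluoromethanesulfonate CC(C)(C)[Si](C)(C)OS(=O)(=O)C(F)(F)F
Why: Silylation of both the primary and the benzylic secondary alcohol under non-acidic conditions.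

Step 17
Reactants: 30 methyl 4-(benzyloxy)-3-{(1S,2S)-1-[4-(benzyloxy)-3-methoxyphenyl]-1,3-bis[(tert-butyldimethylsilyl)oxy]propan-2-yl}-5-methoxybenzoate
Product: 31 (4-(benzyloxy)-3-{(1S,2S)-1-[4-(benzyloxy)-3-methoxyphenyl]-1,3-bis[(tert-butyldimethylsilyl)oxy]propan-2-yl}-5-methoxyphenyl)methanol
Conditions: DIBAL-H (2.5 equiv), CH2Cl2, −78 °C; Rochelle salt work-up
Reagents that add atoms: none
Why: Hydride reduction of the benzoate to the benzylic alcohol, the silyl and benzyl ethers being inert.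

Step 18
Reactants: 31 (4-(benzyloxy)-3-{(1S,2S)-1-[4-(benzyloxy)-3-methoxyphenyl]-1,3-bis[(tert-butyldimethylsilyl)oxy]propan-2-yl}-5-methoxyphenyl)methanol
Product: 32 2-(benzyloxy)-1-{(1S,2S)-1-[4-(benzyloxy)-3-methoxyphenyl]-1,3-bis[(tert-butyldimethylsilyl)oxy]propan-2-yl}-5-(bromomethyl)-3-methoxybenzene
Conditions: CBr4, PPh3, CH2Cl2, 0 °C; used at once
Reagents that add atoms: tetrabromomethane BrC(Br)(Br)Br
Why: Appel bromination under neutral conditions, which the silyl ethers tolerate.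

Step 19
Reactants: 18 (4R)-4-(DBF-methyl)oxolan-2-one; 32 2-(benzyloxy)-1-{(1S,2S)-1-[4-(benzyloxy)-3-methoxyphenyl]-1,3-bis[(tert-butyldimethylsilyl)oxy]propan-2-yl}-5-(bromomethyl)-3-methoxybenzene
Product: 34 (3R,4R)-3-(4-(benzyloxy)-3-{(1S,2S)-1-[4-(benzyloxy)-3-methoxyphenyl]-1,3-bis[(tert-butyldimethylsilyl)oxy]propan-2-yl}-5-methoxybenzyl)-4-(DBF-methyl)oxolan-2-one, via lithium enolate 33 (not isolated)
Conditions: LiHMDS (1.1 equiv), THF, −78 °C; then 32, DMPU, −78 to −30 °C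
Reagents that add atoms: none
Why: Lactone enolate alkylation anti to the C4 substituent, the standard route to trans-3,4-dibenzylbutyrolactones, sets C3 (R).

Step 20
Reactants: 34 (3R,4R)-3-(4-(benzyloxy)-3-{(1S,2S)-1-[4-(benzyloxy)-3-methoxyphenyl]-1,3-bis[(tert-butyldimethylsilyl)oxy]propan-2-yl}-5-methoxybenzyl)-4-(DBF-methyl)oxolan-2-one
Product: 35 (3R,4R)-3-(4-(benzyloxy)-3-{(1S,2S)-1-[4-(benzyloxy)-3-methoxyphenyl]-1,3-dihydroxypropan-2-yl}-5-methoxybenzyl)-4-({(2S,3R)-2-[4-(benzyloxy)-3-methoxyphenyl]-3-(hydroxymethyl)-7-methoxy-2,3-dihydro-1-benzofuran-5-yl}methyl)oxolan-2-one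
Conditions: TBAF (5 equiv), AcOH (5 equiv), THF, 0 °C to rt
Reagents that add atoms: none
Why: Fluoride cleaves the two TBS ethers and the TIPS ether, and the acetic acid buffer keeps the medium from epimerising the lactone α-carbon.

Step 21
Reactants: 35 (3R,4R)-3-(4-(benzyloxy)-3-{(1S,2S)-1-[4-(benzyloxy)-3-methoxyphenyl]-1,3-dihydroxypropan-2-yl}-5-methoxybenzyl)-4-({(2S,3R)-2-[4-(benzyloxy)-3-methoxyphenyl]-3-(hydroxymethyl)-7-methoxy-2,3-dihydro-1-benzofuran-5-yl}methyl)oxolan-2-one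
Product: 36 (3R,4R)-3-{4-hydroxy-3-[(1S,2S)-1,3-dihydroxy-1-(4-hydroxy-3-methoxyphenyl)propan-2-yl]-5-methoxybenzyl}-4-{[(2S,3R)-2-(4-hydroxy-3-methoxyphenyl)-3-(hydroxymethyl)-7-methoxy-2,3-dihydro-1-benzofuran-5-yl]methyl}oxolan-2-one
Conditions: H2 (1 atm), 10% Pd/C, EtOAc/MeOH, rt, stopped at full debenzylation
Reagents that add atoms: none
Why: Hydrogenolysis of the three aryl benzyl ethers under neutral conditions, which avoids acid-induced ring closure of the open unit onto its free ortho phenol.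

**Compound list**
1 | 1-(2-hydroxy-3-methoxyphenyl)ethan-1-one | CC(=O)c1cccc(OC)c1O | starting material
2 | 1-(5-bromo-2-hydroxy-3-methoxyphenyl)ethan-1-one | CC(=O)c1cc(Br)cc(OC)c1O | intermediate
3 | (2E)-1-(5-bromo-2-hydroxy-3-methoxyphenyl)-3-(dimethylamino)prop-2-en-1-one | CN(C)/C=C/C(=O)c1cc(Br)cc(OC)c1O | intermediate (not isolated)
4 | 6-bromo-8-methoxy-4H-chromen-4-one | O=c1ccoc2c(OC)cc(Br)cc12 | intermediate
5 | [4-(benzyloxy)-3-methoxyphenyl]boronic acid | COc1cc(B(O)O)ccc1OCc1ccccc1 | starting material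
6 | (2S)-2-[4-(benzyloxy)-3-methoxyphenyl]-6-bromo-8-methoxy-2,3-dihydro-4H-chromen-4-one | O=C1C[C@@H](c2ccc(OCc3ccccc3)c(OC)c2)Oc2c(OC)cc(Br)cc21 | intermediate
7 | (2S)-2-[4-(benzyloxy)-3-methoxyphenyl]-6-bromo-4,8-dimethoxy-2H-chromene | COC1=C[C@@H](c2ccc(OCc3ccccc3)c(OC)c2)Oc2c(OC)cc(Br)cc21 | intermediate (not isolated)
8 | (2R,3R)-3-[acetoxy(phenyl)-λ3-iodanyl]-2-[4-(benzyloxy)-3-methoxyphenyl]-6-bromo-4,4,8-trimethoxy-3,4-dihydro-2H-chromene (iodanyl group trans to the C2 aryl group; the C2 descriptor changes by priority only) | COC1(OC)[C@H](I(OC(C)=O)c2ccccc2)[C@@H](c2ccc(OCc3ccccc3)c(OC)c2)Oc2c(OC)cc(Br)cc21 | intermediate (not isolated)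
9 | methyl (2S,3S)-2-[4-(benzyloxy)-3-methoxyphenyl]-5-bromo-7-methoxy-2,3-dihydro-1-benzofuran-3-carboxylate | Brc1cc(OC)c2c(c1)[C@H](C(=O)OC)[C@@H](c1ccc(OCc3ccccc3)c(OC)c1)O2 | intermediate
10 | [(2S,3R)-2-[4-(benzyloxy)-3-methoxyphenyl]-5-bromo-7-methoxy-2,3-dihydro-1-benzofuran-3-yl]methanol | Brc1cc(OC)c2c(c1)[C@H](CO)[C@@H](c1ccc(OCc3ccccc3)c(OC)c1)O2 | intermediate
11 | {[(2S,3R)-2-[4-(benzyloxy)-3-methoxyphenyl]-5-bromo-7-methoxy-2,3-dihydro-1-benzofuran-3-yl]methoxy}tri(propan-2-yl)silane | Brc1cc(OC)c2c(c1)[C@H](CO[Si](C(C)C)(C(C)C)C(C)C)[C@@H](c1ccc(OCc3ccccc3)c(OC)c1)O2 | intermediate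
12 | DBF-lithium (aryllithium from 11) | [Li]c1cc(OC)c2c(c1)[C@H](CO[Si](C(C)C)(C(C)C)C(C)C)[C@@H](c1ccc(OCc3ccccc3)c(OC)c1)O2 | intermediate (not isolated)
13 | (2S,3R)-2-[4-(benzyloxy)-3-methoxyphenyl]-7-methoxy-3-({[tri(propan-2-yl)silyl]oxy}methyl)-2,3-dihydro-1-benzofuran-5-carbaldehyde | O=Cc1cc(OC)c2c(c1)[C@H](CO[Si](C(C)C)(C(C)C)C(C)C)[C@@H](c1ccc(OCc3ccccc3)c(OC)c1)O2 | intermediate
14 | dimethyl butanedioate | COC(=O)CCC(=O)OC | starting material
15 | (3E)-4-DBF-3-(methoxycarbonyl)but-3-enoic acid | OC(=O)C/C(C(=O)OC)=C\c1cc(OC)c2c(c1)[C@H](CO[Si](C(C)C)(C(C)C)C(C)C)[C@@H](c1ccc(OCc3ccccc3)c(OC)c1)O2 | intermediate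
16 | (3R)-4-DBF-3-(methoxycarbonyl)butanoic acid | OC(=O)C[C@H](C(=O)OC)Cc1cc(OC)c2c(c1)[C@H](CO[Si](C(C)C)(C(C)C)C(C)C)[C@@H](c1ccc(OCc3ccccc3)c(OC)c1)O2 | intermediate
17 | (3R)-4-DBF-3-(hydroxymethyl)butanoic acid (carboxylate salt in the flask) | OC(=O)C[C@H](CO)Cc1cc(OC)c2c(c1)[C@H](CO[Si](C(C)C)(C(C)C)C(C)C)[C@@H](c1ccc(OCc3ccccc3)c(OC)c1)O2 | intermediate (not isolated)
18 | (4R)-4-(DBF-methyl)oxolan-2-one | O=C1C[C@@H](Cc2cc(OC)c3c(c2)[C@H](CO[Si](C(C)C)(C(C)C)C(C)C)[C@@H](c2ccc(OCc4ccccc4)c(OC)c2)O3)CO1 | intermediate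
19 | methyl 3-bromo-4-hydroxy-5-methoxybenzoate | COC(=O)c1cc(Br)c(O)c(OC)c1 | starting material
20 | methyl 4-(benzyloxy)-3-bromo-5-methoxybenzoate | COC(=O)c1cc(Br)c(OCc2ccccc2)c(OC)c1 | intermediate
21 | 2-ethenyl-4,4,5,5-tetramethyl-1,3,2-dioxaborolane | C=CB1OC(C)(C)C(C)(C)O1 | starting material
22 | methyl 4-(benzyloxy)-3-ethenyl-5-methoxybenzoate | COC(=O)c1cc(C=C)c(OCc2ccccc2)c(OC)c1 | intermediate
23 | 4,4,5,5-tetramethyl-2-(prop-2-en-1-yl)-1,3,2-dioxaborolane | C=CCB1OC(C)(C)C(C)(C)O1 | starting material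
24 | methyl 4-(benzyloxy)-3-methoxy-5-[(1E)-3-(4,4,5,5-tetramethyl-1,3,2-dioxaborolan-2-yl)prop-1-en-1-yl]benzoate | COC(=O)c1cc(/C=C/CB2OC(C)(C)C(C)(C)O2)c(OCc2ccccc2)c(OC)c1 | intermediate
25 | 4-(benzyloxy)-3-methoxybenzaldehyde | COc1cc(C=O)ccc1OCc1ccccc1 | starting material
26 | pinacol borate (O-Bpin ester) of alcohol 27 | COc1cc([C@@H](OB2OC(C)(C)C(C)(C)O2)[C@H](C=C)c2cc(C(=O)OC)cc(OC)c2OCc2ccccc2)ccc1OCc1ccccc1 | intermediate (not isolated)
27 | methyl 4-(benzyloxy)-3-{(1S,2R)-1-[4-(benzyloxy)-3-methoxyphenyl]-1-hydroxybut-3-en-2-yl}-5-methoxybenzoate | COc1cc([C@@H](O)[C@H](C=C)c2cc(C(=O)OC)cc(OC)c2OCc2ccccc2)ccc1OCc1ccccc1 | intermediate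
28 | ozonide of 27 (vinyl group turned into a 1,2,4-trioxolan-3-yl ring; chain centers unchanged; epimer mixture at the trioxolane carbon) | COc1cc([C@@H](O)[C@H](C2OCOO2)c2cc(C(=O)OC)cc(OC)c2OCc2ccccc2)ccc1OCc1ccccc1 | intermediate (not isolated)
29 | methyl 4-(benzyloxy)-3-{(1S,2S)-1-[4-(benzyloxy)-3-methoxyphenyl]-1,3-dihydroxypropan-2-yl}-5-methoxybenzoate | COc1cc([C@@H](O)[C@H](CO)c2cc(C(=O)OC)cc(OC)c2OCc2ccccc2)ccc1OCc1ccccc1 | intermediate
30 | methyl 4-(benzyloxy)-3-{(1S,2S)-1-[4-(benzyloxy)-3-methoxyphenyl]-1,3-bis[(tert-butyldimethylsilyl)oxy]propan-2-yl}-5-methoxybenzoate | COc1cc([C@@H](O[Si](C)(C)C(C)(C)C)[C@H](CO[Si](C)(C)C(C)(C)C)c2cc(C(=O)OC)cc(OC)c2OCc2ccccc2)ccc1OCc1ccccc1 | intermediate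
31 | (4-(benzyloxy)-3-{(1S,2S)-1-[4-(benzyloxy)-3-methoxyphenyl]-1,3-bis[(tert-butyldimethylsilyl)oxy]propan-2-yl}-5-methoxyphenyl)methanol | COc1cc([C@@H](O[Si](C)(C)C(C)(C)C)[C@H](CO[Si](C)(C)C(C)(C)C)c2cc(CO)cc(OC)c2OCc2ccccc2)ccc1OCc1ccccc1 | intermediate
32 | 2-(benzyloxy)-1-{(1S,2S)-1-[4-(benzyloxy)-3-methoxyphenyl]-1,3-bis[(tert-butyldimethylsilyl)oxy]propan-2-yl}-5-(bromomethyl)-3-methoxybenzene | COc1cc([C@@H](O[Si](C)(C)C(C)(C)C)[C@H](CO[Si](C)(C)C(C)(C)C)c2cc(CBr)cc(OC)c2OCc2ccccc2)ccc1OCc1ccccc1 | intermediate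
33 | lithium enolate of 18 (lithium 3-(DBF-methyl)-2,3-dihydrofuran-5-olate; ring stereocenter unchanged) | [Li+].[O-]C1=C[C@@H](Cc2cc(OC)c3c(c2)[C@H](CO[Si](C(C)C)(C(C)C)C(C)C)[C@@H](c2ccc(OCc4ccccc4)c(OC)c2)O3)CO1 | intermediate (not isolated)
34 | (3R,4R)-3-(4-(benzyloxy)-3-{(1S,2S)-1-[4-(benzyloxy)-3-methoxyphenyl]-1,3-bis[(tert-butyldimethylsilyl)oxy]propan-2-yl}-5-methoxybenzyl)-4-(DBF-methyl)oxolan-2-one | COc1cc([C@@H](O[Si](C)(C)C(C)(C)C)[C@H](CO[Si](C)(C)C(C)(C)C)c2cc(C[C@H]3C(=O)OC[C@@H]3Cc3cc(OC)c4c(c3)[C@H](CO[Si](C(C)C)(C(C)C)C(C)C)[C@@H](c3ccc(OCc5ccccc5)c(OC)c3)O4)cc(OC)c2OCc2ccccc2)ccc1OCc1ccccc1 | intermediate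
35 | (3R,4R)-3-(4-(benzyloxy)-3-{(1S,2S)-1-[4-(benzyloxy)-3-methoxyphenyl]-1,3-dihydroxypropan-2-yl}-5-methoxybenzyl)-4-({(2S,3R)-2-[4-(benzyloxy)-3-methoxyphenyl]-3-(hydroxymethyl)-7-methoxy-2,3-dihydro-1-benzofuran-5-yl}methyl)oxolan-2-one | COc1cc([C@@H](O)[C@H](CO)c2cc(C[C@H]3C(=O)OC[C@@H]3Cc3cc(OC)c4c(c3)[C@H](CO)[C@@H](c3ccc(OCc5ccccc5)c(OC)c3)O4)cc(OC)c2OCc2ccccc2)ccc1OCc1ccccc1 | intermediate
36 | (3R,4R)-3-{4-hydroxy-3-[(1S,2S)-1,3-dihydroxy-1-(4-hydroxy-3-methoxyphenyl)propan-2-yl]-5-methoxybenzyl}-4-{[(2S,3R)-2-(4-hydroxy-3-methoxyphenyl)-3-(hydroxymethyl)-7-methoxy-2,3-dihydro-1-benzofuran-5-yl]methyl}oxolan-2-one | COc1cc([C@@H](O)[C@H](CO)c2cc(C[C@H]3C(=O)OC[C@@H]3Cc3cc(OC)c4c(c3)[C@H](CO)[C@@H](c3ccc(O)c(OC)c3)O4)cc(OC)c2O)ccc1O | target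

**Count**
Total steps: 21. Longest linear sequence: 13 (steps 1–10, then 19–21); the other branch is steps 11–18.

**Steps most likely to fail, with fallbacks**

Step 4. The bromine-deactivated ring A may migrate too slowly, so that iodane 8 instead loses H-3 (dehydrogenation) or the C2 aryl group shifts. The fallback sets out from 24 and 25 and returns at 13; it closes the furan ring through the O–C2 bond by acid-induced cycloetherification. Boronate 24 and aldehyde 25 are combined as in step 14 but with (R)-TRIP, which should give, through the pinacol borate of the enantiomeric adduct F1, the enantiomeric anti homoallylic alcohol F2. Ozonolysis and NaBH4 as in step 15 lead through the ozonide F3 to the (1R,2R)-diol F4. Hydrogenolysis (H2, Pd/C, EtOAc) frees both phenols to give the bis-phenol diol F5. BF3·OEt2 in CH2Cl2 at −20 °C ionises the benzylic alcohol, and the ortho phenol traps the cation to give the trans-dihydrobenzofuran hydroxy ester F6 (C3 retained from F4, C2 set trans to it). BnBr/K2CO3 in acetone re-protects the phenol as the benzyl ether F7, TIPSCl/imidazole gives the silyl ether F8, DIBAL-H reduces the ester to the benzylic alcohol F9, and MnO2 in CH2Cl2 oxidises it to aldehyde 13, from which steps 8–10 follow.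

Step 14. The γ-aryl allylboronate may add so slowly that the uncatalysed background reaction erodes facial selectivity, and any E-to-Z isomerisation of 24 would erode anti selectivity. The fallback sets out from 20 and 25 and returns at 29; it builds the Cα–Cβ bond by an auxiliary-controlled anti-aldol. Coupling of bromide 20 with the zinc enolate BrZnCH2CO2C(CH3)3 (Pd(dba)2, Q-Phos, THF, rt) should give the tert-butyl arylacetate F10. TFA in CH2Cl2 gives the arylacetic acid F11. Pivaloyl chloride/Et3N and then lithiated (4S)-4-benzyl-1,3-oxazolidin-2-one give the imide F12. The magnesium-halide-catalysed anti-aldol with 25 (MgCl2 10 mol %, Et3N, Me3SiCl, EtOAc, rt), in which the chelated Z-enolate reacts on the face away from the benzyl group, should give the silylated anti adduct F13; TFA/MeOH desilylates it to the anti aldol F14. LiBH4 (THF, 1 equiv H2O, 0 °C) removes the auxiliary reductively to give diol 29.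

Step 3. Protodeboronation of the electron-rich boronic acid may outrun insertion, or facial selectivity at C2 may be insufficient, which would lower the enantiomeric purity of the whole ring-closed unit. The fallback sets out from 2 and 25 and returns at 6; it replaces asymmetric C–C bond formation by a kinetic resolution. Claisen–Schmidt condensation of 2 with 25 (KOH, EtOH) gives the 2'-hydroxychalcone F15. NaOAc in refluxing EtOH cyclises it to the racemic flavanone F16. Asymmetric transfer hydrogenation (RuCl(p-cymene)[(R,R)-TsDPEN], HCO2H/Et3N, EtOAc) should reduce the (2R) enantiomer to the cis-flavan-4-ol F17 and leave (2S)-flavanone 6, separated by chromatography.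

**Further compounds**
F1 | step 4 | pinacol borate (O-Bpin ester) of F2 | COc1cc([C@H](OB2OC(C)(C)C(C)(C)O2)[C@@H](C=C)c2cc(C(=O)OC)cc(OC)c2OCc2ccccc2)ccc1OCc1ccccc1
F2 | step 4 | methyl 4-(benzyloxy)-3-{(1R,2S)-1-[4-(benzyloxy)-3-methoxyphenyl]-1-hydroxybut-3-en-2-yl}-5-methoxybenzoate | COc1cc([C@H](O)[C@@H](C=C)c2cc(C(=O)OC)cc(OC)c2OCc2ccccc2)ccc1OCc1ccccc1
F3 | step 4 | ozonide of F2 (1,2,4-trioxolan-3-yl in place of vinyl; epimer mixture at the trioxolane carbon) | COc1cc([C@H](O)[C@@H](C2OCOO2)c2cc(C(=O)OC)cc(OC)c2OCc2ccccc2)ccc1OCc1ccccc1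
F4 | step 4 | methyl 4-(benzyloxy)-3-{(1R,2R)-1-[4-(benzyloxy)-3-methoxyphenyl]-1,3-dihydroxypropan-2-yl}-5-methoxybenzoate | COc1cc([C@H](O)[C@@H](CO)c2cc(C(=O)OC)cc(OC)c2OCc2ccccc2)ccc1OCc1ccccc1
F5 | step 4 | methyl 3-[(1R,2R)-1,3-dihydroxy-1-(4-hydroxy-3-methoxyphenyl)propan-2-yl]-4-hydroxy-5-methoxybenzoate | COc1cc([C@H](O)[C@@H](CO)c2cc(C(=O)OC)cc(OC)c2O)ccc1O
F6 | step 4 | methyl (2S,3R)-2-(4-hydroxy-3-methoxyphenyl)-3-(hydroxymethyl)-7-methoxy-2,3-dihydro-1-benzofuran-5-carboxylate | COC(=O)c1cc(OC)c2c(c1)[C@H](CO)[C@@H](c1ccc(O)c(OC)c1)O2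
F7 | step 4 | methyl (2S,3R)-2-[4-(benzyloxy)-3-methoxyphenyl]-3-(hydroxymethyl)-7-methoxy-2,3-dihydro-1-benzofuran-5-carboxylate | COC(=O)c1cc(OC)c2c(c1)[C@H](CO)[C@@H](c1ccc(OCc3ccccc3)c(OC)c1)O2
F8 | step 4 | methyl (2S,3R)-2-[4-(benzyloxy)-3-methoxyphenyl]-7-methoxy-3-({[tri(propan-2-yl)silyl]oxy}methyl)-2,3-dihydro-1-benzofuran-5-carboxylate | COC(=O)c1cc(OC)c2c(c1)[C@H](CO[Si](C(C)C)(C(C)C)C(C)C)[C@@H](c1ccc(OCc3ccccc3)c(OC)c1)O2
F9 | step 4 | DBF-methanol: [(2S,3R)-2-[4-(benzyloxy)-3-methoxyphenyl]-7-methoxy-3-({[tri(propan-2-yl)silyl]oxy}methyl)-2,3-dihydro-1-benzofuran-5-yl]methanol | OCc1cc(OC)c2c(c1)[C@H](CO[Si](C(C)C)(C(C)C)C(C)C)[C@@H](c1ccc(OCc3ccccc3)c(OC)c1)O2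
F10 | step 14 | methyl 4-(benzyloxy)-3-(2-tert-butoxy-2-oxoethyl)-5-methoxybenzoate | COC(=O)c1cc(CC(=O)OC(C)(C)C)c(OCc2ccccc2)c(OC)c1
F11 | step 14 | [2-(benzyloxy)-3-methoxy-5-(methoxycarbonyl)phenyl]acetic acid | COC(=O)c1cc(CC(=O)O)c(OCc2ccccc2)c(OC)c1
F12 | step 14 | methyl 4-(benzyloxy)-3-{2-[(4S)-4-benzyl-2-oxo-1,3-oxazolidin-3-yl]-2-oxoethyl}-5-methoxybenzoate | COC(=O)c1cc(CC(=O)N2[C@@H](Cc3ccccc3)COC2=O)c(OCc2ccccc2)c(OC)c1
F13 | step 14 | O-trimethylsilyl ether of F14 | COc1cc([C@@H](O[Si](C)(C)C)[C@H](C(=O)N2[C@@H](Cc3ccccc3)COC2=O)c2cc(C(=O)OC)cc(OC)c2OCc2ccccc2)ccc1OCc1ccccc1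
F14 | step 14 | methyl 4-(benzyloxy)-3-{(2R,3S)-1-[(4S)-4-benzyl-2-oxo-1,3-oxazolidin-3-yl]-3-[4-(benzyloxy)-3-methoxyphenyl]-3-hydroxy-1-oxopropan-2-yl}-5-methoxybenzoate | COc1cc([C@@H](O)[C@H](C(=O)N2[C@@H](Cc3ccccc3)COC2=O)c2cc(C(=O)OC)cc(OC)c2OCc2ccccc2)ccc1OCc1ccccc1
F15 | step 3 | (2E)-3-[4-(benzyloxy)-3-methoxyphenyl]-1-(5-bromo-2-hydroxy-3-methoxyphenyl)prop-2-en-1-one | O=C(/C=C/c1ccc(OCc2ccccc2)c(OC)c1)c1cc(Br)cc(OC)c1O
F16 | step 3 | racemic 2-[4-(benzyloxy)-3-methoxyphenyl]-6-bromo-8-methoxy-2,3-dihydro-4H-chromen-4-one | O=C1CC(c2ccc(OCc3ccccc3)c(OC)c2)Oc2c(OC)cc(Br)cc21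
F17 | step 3 | (2R,4R)-2-[4-(benzyloxy)-3-methoxyphenyl]-6-bromo-8-methoxy-3,4-dihydro-2H-chromen-4-ol | O[C@@H]1C[C@H](c2ccc(OCc3ccccc3)c(OC)c2)Oc2c(OC)cc(Br)cc21
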